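**Plan**

1. Retrosynthesis: the C12–C13 bond is cut first (aldol; imide closed last). Then the C5–C10 and C7–C8 bonds are cut in one stroke, which opens both rings to one acyclic chloro enynone. Its chain is cut at C9–C8 (epoxide opening by an alkynylalane), C9=C10 (cross-metathesis) and C1–C2 (carbonyl allylation).
2. Forward: the chain is joined linearly (C2–C7 from mesityl oxide and an allylsilane, then C1/C10/C20, then C9/C11/C12, then C8/C17). Ring A and then ring B close in one gold-catalysed double keto-ene cyclisation. The side chain is finished by an Evans aldol and imide closure.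
3. Enabling feature: C6, the one oxygen-bearing ring carbon, lies between C5 (shared by rings A and B) and C7 (ring B), so a C6 ketone turns both into enol carbons. C10 bears a methyl and C8 an exocyclic methylene, i.e. the hydrogen adducts of a C10=C20 alkene and a C8≡C17 alkyne.
4. Stereochemistry: C2 by catalytic asymmetric allylation and Appel inversion; C9 by Sharpless epoxidation and invertive epoxide opening; C10 and C5 relayed from the C2 chloride (equatorial in the chair of the key step); C6 by substrate-controlled reduction; C12/C13 by the Evans auxiliary.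
5. Helpers put in and taken out: C6 ketone level (reduced in step 15), dioxolane, tert-butyl ester, C-silyl and O-silyl groups, thionocarbonate, oxazolidinone.

Key step: step 14

Remark: atoms are named throughout by the labdane numbering of the target (ring carbons C1–C10, side chain C11/C12, imide carbons C13–C16, exocyclic methylene C17, gem-dimethyl C18/C19, angular methyl C20); all carbon building blocks and the auxiliary are taken to be commercial.

**Route**

Step 1
Reactants: 1 4-methylpent-3-en-2-one (mesityl oxide); 2 allyltrimethylsilane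
Product: 3 4,4-dimethylhept-6-en-2-one
Conditions: TiCl4, CH2Cl2, −78 °C; aqueous work-up
Reagents that add atoms: none
Why: Hosomi–Sakurai conjugate allylation, in which the TiCl4-activated enone is attacked at its disubstituted beta carbon by the allylsilane, builds the quaternary C4 with both methyl groups and leaves a terminal alkene as the masked C2 aldehyde.

Step 2
Reactants: 3 4,4-dimethylhept-6-en-2-one
Product: 4 2-(2,2-dimethylpent-4-en-1-yl)-2-methyl-1,3-dioxolane
Conditions: ethylene glycol, TsOH·H2O (cat.), toluene, reflux, Dean–Stark trap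
Reagents that add atoms: ethylene glycol, OCCO
Why: Acid-catalysed ketalisation with azeotropic removal of water masks the C6 ketone against the hydride and organoaluminium reagents used later.

Step 3
Reactants: 4 2-(2,2-dimethylpent-4-en-1-yl)-2-methyl-1,3-dioxolane
Product: 5 3,3-dimethyl-4-(2-methyl-1,3-dioxolan-2-yl)butanal
Conditions: O3, CH2Cl2, −78 °C; then Me2S, −78 °C to rt
Reagents that add atoms: ozone, [O-][O+]=O
Why: Ozonolysis with reductive work-up cleaves the terminal alkene to the C2 aldehyde while the ketal is inert.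

Step 4
Reactants: 5 3,3-dimethyl-4-(2-methyl-1,3-dioxolan-2-yl)butanal; 6 tert-butyl 2-(bromomethyl)prop-2-enoate
Product: 7 tert-butyl (4R)-4-hydroxy-6,6-dimethyl-2-methylidene-7-(2-methyl-1,3-dioxolan-2-yl)heptanoate
Conditions: CrCl2 (10 mol %), chiral carbazole-based bis(oxazoline) ligand (enantiomer that gives the 4R carbinol), Mn powder, Me3SiCl, THF, rt; aqueous citric acid work-up
Reagents that add atoms: none
Why: Catalytic asymmetric Nozaki–Hiyama–Kishi 2-(alkoxycarbonyl)allylation, in which the allylchromium species made from 6 adds to the aldehyde inside the chiral ligand sphere, sets the C2 carbinol as R by catalyst control, and the tert-butyl ester holds back lactonisation.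

Step 5
Reactants: 7 tert-butyl (4R)-4-hydroxy-6,6-dimethyl-2-methylidene-7-(2-methyl-1,3-dioxolan-2-yl)heptanoate
Product: 8 tert-butyl (4S)-4-chloro-6,6-dimethyl-2-methylidene-7-(2-methyl-1,3-dioxolan-2-yl)heptanoate
Conditions: PPh3, CCl4, CH2Cl2, 40 °C
Reagents that add atoms: tetrachloromethane, ClC(Cl)(Cl)Cl
Why: Appel reaction, in which chloride displaces the alkoxyphosphonium group in an SN2 step, turns the R carbinol into the S chloride with inversion and so installs the later stereocontrol element at C2.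

Step 6
Reactants: 9 but-3-en-1-ol
Product: 10 (but-3-en-1-yloxy)(tert-butyl)diphenylsilane
Conditions: t-BuPh2SiCl, imidazole, CH2Cl2, rt
Reagents that add atoms: tert-butyl(chloro)diphenylsilane, CC(C)(C)[Si](Cl)(c1ccccc1)c1ccccc1
Why: Silylation of the primary alcohol gives an ether that withstands hydride, organoaluminium, base, mild acid and the gold catalyst.

Step 7
Reactants: 8 tert-butyl (4S)-4-chloro-6,6-dimethyl-2-methylidene-7-(2-methyl-1,3-dioxolan-2-yl)heptanoate; 10 (but-3-en-1-yloxy)(tert-butyl)diphenylsilane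
Product: 11 tert-butyl (2E)-5-[(tert-butyldiphenylsilyl)oxy]-2-[(2S)-2-chloro-4,4-dimethyl-5-(2-methyl-1,3-dioxolan-2-yl)pentyl]pent-2-enoate
Conditions: second-generation Hoveyda–Grubbs catalyst (5 mol %), 10 (3 equiv), CH2Cl2, 40 °C
Reagents that add atoms: none
Why: Olefin cross-metathesis of the 1,1-disubstituted acrylate with the terminal alkene, driven by loss of ethene, should give the trisubstituted enoate as the E isomer, in which the new alkyl group is trans to the ester.

Step 8
Reactants: 11 tert-butyl (2E)-5-[(tert-butyldiphenylsilyl)oxy]-2-[(2S)-2-chloro-4,4-dimethyl-5-(2-methyl-1,3-dioxolan-2-yl)pentyl]pent-2-enoate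
Product: 12 (2E)-5-[(tert-butyldiphenylsilyl)oxy]-2-[(2S)-2-chloro-4,4-dimethyl-5-(2-methyl-1,3-dioxolan-2-yl)pentyl]pent-2-en-1-ol
Conditions: iBu2AlH, CH2Cl2, −78 to −20 °C; Rochelle salt work-up
Reagents that add atoms: none
Why: 1,2-Reduction of the enoate by the aluminium hydride gives the allylic alcohol needed for directed epoxidation and leaves chloride, ketal and silyl ether untouched.

Step 9
Reactants: 12 (2E)-5-[(tert-butyldiphenylsilyl)oxy]-2-[(2S)-2-chloro-4,4-dimethyl-5-(2-methyl-1,3-dioxolan-2-yl)pentyl]pent-2-en-1-ol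
Product: 13 {(2S,3S)-3-{2-[(tert-butyldiphenylsilyl)oxy]ethyl}-2-[(2S)-2-chloro-4,4-dimethyl-5-(2-methyl-1,3-dioxolan-2-yl)pentyl]oxiran-2-yl}methanol
Conditions: Ti(OiPr)4 (10 mol %), diethyl L-(+)-tartrate (12 mol %), t-BuOOH, 4 Å molecular sieves, CH2Cl2, −20 °C
Reagents that add atoms: tert-butyl hydroperoxide, CC(C)(C)OO
Why: Sharpless asymmetric epoxidation, in which the titanium tartrate complex delivers oxygen to one face of the E allylic alcohol under reagent control, gives the 2S,3S epoxide and thereby fixes the configuration that C9 will have after inversion.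

Step 10
Reactants: 13 {(2S,3S)-3-{2-[(tert-butyldiphenylsilyl)oxy]ethyl}-2-[(2S)-2-chloro-4,4-dimethyl-5-(2-methyl-1,3-dioxolan-2-yl)pentyl]oxiran-2-yl}methanol; 14 ethynyltrimethylsilane
Product: 15 (2R,3S)-3-{2-[(tert-butyldiphenylsilyl)oxy]ethyl}-2-[(2S)-2-chloro-4,4-dimethyl-5-(2-methyl-1,3-dioxolan-2-yl)pentyl]-5-(trimethylsilyl)pent-4-yne-1,2-diol
Conditions: 14, n-BuLi, then Et2AlCl, toluene, 0 °C (forms Et2AlC≡CSiMe3); then 13, toluene, 0 °C to rt; Rochelle salt work-up
Reagents that add atoms: none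
Why: Opening of the 2,3-epoxy alcohol by the alkynylalane, directed by the aluminium alkoxide to the distal epoxide carbon C9 and proceeding with SN2 inversion, sets C9 and brings in C8 and C17 as the alkyne.

Step 11
Reactants: 15 (2R,3S)-3-{2-[(tert-butyldiphenylsilyl)oxy]ethyl}-2-[(2S)-2-chloro-4,4-dimethyl-5-(2-methyl-1,3-dioxolan-2-yl)pentyl]-5-(trimethylsilyl)pent-4-yne-1,2-diol
Product: 16 (4R)-4-{(3S)-5-[(tert-butyldiphenylsilyl)oxy]-1-(trimethylsilyl)pent-1-yn-3-yl}-4-[(2S)-2-chloro-4,4-dimethyl-5-(2-methyl-1,3-dioxolan-2-yl)pentyl]-1,3-dioxolane-2-thione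
Conditions: 1,1'-thiocarbonyldiimidazole, DMAP (cat.), toluene, 80 °C
Reagents that add atoms: 1,1'-thiocarbonyldiimidazole, S=C(n1ccnc1)n1ccnc1
Why: The primary and the tertiary hydroxyl of the 1,2-diol close to the five-membered cyclic thionocarbonate, the substrate of the Corey–Winter olefination.

Step 12
Reactants: 16 (4R)-4-{(3S)-5-[(tert-butyldiphenylsilyl)oxy]-1-(trimethylsilyl)pent-1-yn-3-yl}-4-[(2S)-2-chloro-4,4-dimethyl-5-(2-methyl-1,3-dioxolan-2-yl)pentyl]-1,3-dioxolane-2-thione
Product: 17 2-[(4S,7R)-7-{2-[(tert-butyldiphenylsilyl)oxy]ethyl}-4-chloro-2,2-dimethyl-6-methylidene-9-(trimethylsilyl)non-8-yn-1-yl]-2-methyl-1,3-dioxolane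
Conditions: P(OMe)3, 110 °C
Reagents that add atoms: none
Why: Corey–Winter olefination, by thiophilic attack of the phosphite and loss of CO2, converts the diol carbons into the 1,1-disubstituted C10=C20 alkene without touching the neighbouring C9 centre.

Step 13
Reactants: 17 2-[(4S,7R)-7-{2-[(tert-butyldiphenylsilyl)oxy]ethyl}-4-chloro-2,2-dimethyl-6-methylidene-9-(trimethylsilyl)non-8-yn-1-yl]-2-methyl-1,3-dioxolane
Product: 18 (6S,9R)-9-{2-[(tert-butyldiphenylsilyl)oxy]ethyl}-6-chloro-4,4-dimethyl-8-methylideneundec-10-yn-2-one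
Conditions: K2CO3 (cat.), MeOH, rt; then 1 M HCl, THF, rt
Reagents that add atoms: water, O
Why: Methanolysis of the C–Si bond of the alkyne and acid hydrolysis of the dioxolane free the terminal alkyne and the C6 ketone while the bulky silyl ether and the secondary chloride persist.

Step 14
Reactants: 18 (6S,9R)-9-{2-[(tert-butyldiphenylsilyl)oxy]ethyl}-6-chloro-4,4-dimethyl-8-methylideneundec-10-yn-2-one
Product: 20 (4S,4aR,6S,8aS)-4-{2-[(tert-butyldiphenylsilyl)oxy]ethyl}-6-chloro-4a,8,8-trimethyl-3-methylideneoctahydronaphthalen-1(2H)-one, via ring-A methyl ketone 19 (not isolated)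
Conditions: chloro[1,3-bis(2,6-diisopropylphenyl)imidazol-2-ylidene]gold (5 mol %), AgNTf2 (silver bis(trifluoromethanesulfonyl)imide, 5 mol %), 4 Å molecular sieves, toluene (0.02 M), 80 °C
Reagents that add atoms: none
Why: Proposed new method: the cationic monovalent gold centre activates the 1,1-disubstituted C10=C20 alkene of 18, and the C5 enol of the C6 ketone, the only nucleophile that reaches it through a six-membered chair, adds to C10 in the Markovnikov sense (C5–C10 bond; protodeauration turns C20 into the angular methyl) to give 19, whose C7 enol is now held next to the terminal alkyne and adds anti to the gold-bound triple bond (C7–C8 bond; protodeauration gives the C8=C17 methylene) to give 20. The closest known reaction types are the gold-catalysed intramolecular hydroalkylation of unactivated alkenes by simple ketones, the gold-catalysed Conia-ene cyclisation of ketone enols or silyl enol ethers onto alkynes and the thermal tandem Conia-ene reaction; new is that one ketone uses both alpha carbons in turn on an alkene and an alkyne in one flask. Ring A closes in the 6-exo-trig mode and ring B in the 6-exo-dig mode. C10 is controlled by the C2 chloride, which stays equatorial in the chair while the methyl group rather than the larger C9 branch goes axial; C5 is set by the equatorial acetyl group in the same chair and stays under thermodynamic control as a ketone alpha carbon (trans ring fusion); C9 is carried in unchanged from 18. The step needs chemoselection between two enols and two pi bonds, which ring size secures because every other pairing would close a four-, eight- or ten-membered ring, and it needs the chloride and the doubly activated C9–H to survive, which the absence of base and of free carbocations should secure.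

Step 15
Reactants: 20 (4S,4aR,6S,8aS)-4-{2-[(tert-butyldiphenylsilyl)oxy]ethyl}-6-chloro-4a,8,8-trimethyl-3-methylideneoctahydronaphthalen-1(2H)-one
Product: 21 (1R,4S,4aR,6S,8aS)-4-{2-[(tert-butyldiphenylsilyl)oxy]ethyl}-6-chloro-4a,8,8-trimethyl-3-methylidenedecahydronaphthalen-1-ol
Conditions: NaBH4, CeCl3·7H2O, MeOH, −40 to 0 °C
Reagents that add atoms: none
Why: Luche reduction, in which hydride reaches the C6 carbonyl from the alpha face because the beta face is shielded by the syn-axial methyl groups on C4 and C10, gives the axial 6-beta alcohol and outruns migration of the beta,gamma double bond.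

Step 16
Reactants: 21 (1R,4S,4aR,6S,8aS)-4-{2-[(tert-butyldiphenylsilyl)oxy]ethyl}-6-chloro-4a,8,8-trimethyl-3-methylidenedecahydronaphthalen-1-ol
Product: 22 (1R,4S,4aR,6S,8aS)-6-chloro-4-(2-hydroxyethyl)-4a,8,8-trimethyl-3-methylidenedecahydronaphthalen-1-ol
Conditions: Bu4NF, THF, 0 °C to rt
Reagents that add atoms: none
Why: Fluoride-induced cleavage of the silyl ether frees the primary C12 alcohol.

Step 17
Reactants: 22 (1R,4S,4aR,6S,8aS)-6-chloro-4-(2-hydroxyethyl)-4a,8,8-trimethyl-3-methylidenedecahydronaphthalen-1-ol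
Product: 23 [(1S,4R,4aS,7S,8aR)-7-chloro-4-hydroxy-5,5,8a-trimethyl-2-methylidenedecahydronaphthalen-1-yl]acetaldehyde
Conditions: TEMPO (10 mol %), PhI(OAc)2, CH2Cl2, rt
Reagents that add atoms: none
Why: Oxoammonium (TEMPO) oxidation selects the primary alcohol over the hindered axial secondary alcohol and stops at the aldehyde.

Step 18
Reactants: 24 (4R)-4-benzyl-1,3-oxazolidin-2-one; 25 methyl 4-chloro-4-oxobutanoate
Product: 26 methyl 4-[(4R)-4-benzyl-2-oxo-1,3-oxazolidin-3-yl]-4-oxobutanoate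
Conditions: n-BuLi, THF, −78 °C; then 25, −78 to 0 °C
Reagents that add atoms: none
Why: N-Acylation of the lithiated oxazolidinone by the acid chloride gives the Evans imide that carries C13 to C16.

Step 19
Reactants: 23 [(1S,4R,4aS,7S,8aR)-7-chloro-4-hydroxy-5,5,8a-trimethyl-2-methylidenedecahydronaphthalen-1-yl]acetaldehyde; 26 methyl 4-[(4R)-4-benzyl-2-oxo-1,3-oxazolidin-3-yl]-4-oxobutanoate
Product: 27 methyl (3R,4S)-3-{[(4R)-4-benzyl-2-oxo-1,3-oxazolidin-3-yl]carbonyl}-5-[(1S,4R,4aS,7S,8aR)-7-chloro-4-hydroxy-5,5,8a-trimethyl-2-methylidenedecahydronaphthalen-1-yl]-4-hydroxypentanoate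
Conditions: 26, Bu2BOTf, iPr2NEt, CH2Cl2, −78 to 0 °C; then 23, −78 to 0 °C; pH 7 buffer, MeOH, H2O2, 0 °C
Reagents that add atoms: none
Why: Evans syn-aldol reaction, in which the Z boron enolate of 26 adds to aldehyde 23 through a chair transition state with one enolate face shielded by the benzyl group of the R auxiliary, sets C12 as S and C13 as R.

Step 20
Reactants: 27 methyl (3R,4S)-3-{[(4R)-4-benzyl-2-oxo-1,3-oxazolidin-3-yl]carbonyl}-5-[(1S,4R,4aS,7S,8aR)-7-chloro-4-hydroxy-5,5,8a-trimethyl-2-methylidenedecahydronaphthalen-1-yl]-4-hydroxypentanoate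
Product: 28 haterumaimide F, (3R)-3-{(1S)-2-[(1S,4R,4aS,7S,8aR)-7-chloro-4-hydroxy-5,5,8a-trimethyl-2-methylidenedecahydronaphthalen-1-yl]-1-hydroxyethyl}pyrrolidine-2,5-dione
Conditions: NH3 (7 M in MeOH), 0 °C to rt
Reagents that add atoms: ammonia, N
Why: Ammonolysis followed by five-membered ring closure, in which the primary amide formed at one acyl group attacks the other and expels methanol and the oxazolidinone, forms the succinimide under mild conditions that should leave C12 and C13 untouched.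

**Compound list**

1 | 4-methylpent-3-en-2-one (mesityl oxide) | CC(=O)C=C(C)C | starting material
2 | allyltrimethylsilane | C=CC[Si](C)(C)C | starting material
3 | 4,4-dimethylhept-6-en-2-one | CC(=O)CC(C)(C)CC=C | intermediate
4 | 2-(2,2-dimethylpent-4-en-1-yl)-2-methyl-1,3-dioxolane | C=CCC(C)(C)CC1(C)OCCO1 | intermediate
5 | 3,3-dimethyl-4-(2-methyl-1,3-dioxolan-2-yl)butanal | O=CCC(C)(C)CC1(C)OCCO1 | intermediate
6 | tert-butyl 2-(bromomethyl)prop-2-enoate | C=C(CBr)C(=O)OC(C)(C)C | starting material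
7 | tert-butyl (4R)-4-hydroxy-6,6-dimethyl-2-methylidene-7-(2-methyl-1,3-dioxolan-2-yl)heptanoate | C=C(C[C@H](O)CC(C)(C)CC1(C)OCCO1)C(=O)OC(C)(C)C | intermediate
8 | tert-butyl (4S)-4-chloro-6,6-dimethyl-2-methylidene-7-(2-methyl-1,3-dioxolan-2-yl)heptanoate | C=C(C[C@@H](Cl)CC(C)(C)CC1(C)OCCO1)C(=O)OC(C)(C)C | intermediate
9 | but-3-en-1-ol | C=CCCO | starting material
10 | (but-3-en-1-yloxy)(tert-butyl)diphenylsilane | C=CCCO[Si](c1ccccc1)(c1ccccc1)C(C)(C)C | intermediate
11 | tert-butyl (2E)-5-[(tert-butyldiphenylsilyl)oxy]-2-[(2S)-2-chloro-4,4-dimethyl-5-(2-methyl-1,3-dioxolan-2-yl)pentyl]pent-2-enoate | CC(C)(C)OC(=O)/C(C[C@@H](Cl)CC(C)(C)CC1(C)OCCO1)=C/CCO[Si](c1ccccc1)(c1ccccc1)C(C)(C)C | intermediate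
12 | (2E)-5-[(tert-butyldiphenylsilyl)oxy]-2-[(2S)-2-chloro-4,4-dimethyl-5-(2-methyl-1,3-dioxolan-2-yl)pentyl]pent-2-en-1-ol | OC/C(C[C@@H](Cl)CC(C)(C)CC1(C)OCCO1)=C/CCO[Si](c1ccccc1)(c1ccccc1)C(C)(C)C | intermediate
13 | {(2S,3S)-3-{2-[(tert-butyldiphenylsilyl)oxy]ethyl}-2-[(2S)-2-chloro-4,4-dimethyl-5-(2-methyl-1,3-dioxolan-2-yl)pentyl]oxiran-2-yl}methanol | OC[C@]1(C[C@@H](Cl)CC(C)(C)CC2(C)OCCO2)O[C@H]1CCO[Si](c1ccccc1)(c1ccccc1)C(C)(C)C | intermediate
14 | ethynyltrimethylsilane | C#C[Si](C)(C)C | starting material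
15 | (2R,3S)-3-{2-[(tert-butyldiphenylsilyl)oxy]ethyl}-2-[(2S)-2-chloro-4,4-dimethyl-5-(2-methyl-1,3-dioxolan-2-yl)pentyl]-5-(trimethylsilyl)pent-4-yne-1,2-diol | OC[C@@](O)(C[C@@H](Cl)CC(C)(C)CC1(C)OCCO1)[C@H](C#C[Si](C)(C)C)CCO[Si](c1ccccc1)(c1ccccc1)C(C)(C)C | intermediate
16 | (4R)-4-{(3S)-5-[(tert-butyldiphenylsilyl)oxy]-1-(trimethylsilyl)pent-1-yn-3-yl}-4-[(2S)-2-chloro-4,4-dimethyl-5-(2-methyl-1,3-dioxolan-2-yl)pentyl]-1,3-dioxolane-2-thione | S=C1OC[C@@](C[C@@H](Cl)CC(C)(C)CC2(C)OCCO2)([C@H](C#C[Si](C)(C)C)CCO[Si](c2ccccc2)(c2ccccc2)C(C)(C)C)O1 | intermediate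
17 | 2-[(4S,7R)-7-{2-[(tert-butyldiphenylsilyl)oxy]ethyl}-4-chloro-2,2-dimethyl-6-methylidene-9-(trimethylsilyl)non-8-yn-1-yl]-2-methyl-1,3-dioxolane | CC1(CC(C)(C)C[C@H](Cl)CC(=C)[C@H](C#C[Si](C)(C)C)CCO[Si](c2ccccc2)(c2ccccc2)C(C)(C)C)OCCO1 | intermediate
18 | (6S,9R)-9-{2-[(tert-butyldiphenylsilyl)oxy]ethyl}-6-chloro-4,4-dimethyl-8-methylideneundec-10-yn-2-one | CC(=O)CC(C)(C)C[C@H](Cl)CC(=C)[C@H](C#C)CCO[Si](c1ccccc1)(c1ccccc1)C(C)(C)C | intermediate
19 | 1-[(1S,2R,4S)-2-{(3S)-5-[(tert-butyldiphenylsilyl)oxy]pent-1-yn-3-yl}-4-chloro-2,6,6-trimethylcyclohexyl]ethan-1-one | CC(=O)[C@H]1C(C)(C)C[C@H](Cl)C[C@]1(C)[C@H](C#C)CCO[Si](c1ccccc1)(c1ccccc1)C(C)(C)C | intermediate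
20 | (4S,4aR,6S,8aS)-4-{2-[(tert-butyldiphenylsilyl)oxy]ethyl}-6-chloro-4a,8,8-trimethyl-3-methylideneoctahydronaphthalen-1(2H)-one | C=C1CC(=O)[C@H]2C(C)(C)C[C@H](Cl)C[C@]2(C)[C@H]1CCO[Si](c1ccccc1)(c1ccccc1)C(C)(C)C | intermediate
21 | (1R,4S,4aR,6S,8aS)-4-{2-[(tert-butyldiphenylsilyl)oxy]ethyl}-6-chloro-4a,8,8-trimethyl-3-methylidenedecahydronaphthalen-1-ol | C=C1C[C@@H](O)[C@H]2C(C)(C)C[C@H](Cl)C[C@]2(C)[C@H]1CCO[Si](c1ccccc1)(c1ccccc1)C(C)(C)C | intermediate
22 | (1R,4S,4aR,6S,8aS)-6-chloro-4-(2-hydroxyethyl)-4a,8,8-trimethyl-3-methylidenedecahydronaphthalen-1-ol | C=C1C[C@@H](O)[C@H]2C(C)(C)C[C@H](Cl)C[C@]2(C)[C@H]1CCO | intermediate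
23 | [(1S,4R,4aS,7S,8aR)-7-chloro-4-hydroxy-5,5,8a-trimethyl-2-methylidenedecahydronaphthalen-1-yl]acetaldehyde | C=C1C[C@@H](O)[C@H]2C(C)(C)C[C@H](Cl)C[C@]2(C)[C@H]1CC=O | intermediate
24 | (4R)-4-benzyl-1,3-oxazolidin-2-one | O=C1N[C@H](Cc2ccccc2)CO1 | starting material
25 | methyl 4-chloro-4-oxobutanoate | COC(=O)CCC(Cl)=O | starting material
26 | methyl 4-[(4R)-4-benzyl-2-oxo-1,3-oxazolidin-3-yl]-4-oxobutanoate | COC(=O)CCC(=O)N1[C@H](Cc2ccccc2)COC1=O | intermediate
27 | methyl (3R,4S)-3-{[(4R)-4-benzyl-2-oxo-1,3-oxazolidin-3-yl]carbonyl}-5-[(1S,4R,4aS,7S,8aR)-7-chloro-4-hydroxy-5,5,8a-trimethyl-2-methylidenedecahydronaphthalen-1-yl]-4-hydroxypentanoate | C=C1C[C@@H](O)[C@H]2C(C)(C)C[C@H](Cl)C[C@]2(C)[C@H]1C[C@H](O)[C@@H](CC(=O)OC)C(=O)N1[C@H](Cc2ccccc2)COC1=O | intermediate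
28 | haterumaimide F, (3R)-3-{(1S)-2-[(1S,4R,4aS,7S,8aR)-7-chloro-4-hydroxy-5,5,8a-trimethyl-2-methylidenedecahydronaphthalen-1-yl]-1-hydroxyethyl}pyrrolidine-2,5-dione | C=C1C[C@@H](O)[C@H]2C(C)(C)C[C@H](Cl)C[C@]2(C)[C@H]1C[C@H](O)[C@H]1CC(=O)NC1=O | target

**Step count and risks**

Total step count: 20. Longest linear sequence: 18 steps (steps 1–5, 7–17, 19 and 20).

Steps most likely to fail:

1. Step 14 (gold-catalysed double keto-ene cyclisation). What may go wrong: attack of the C10=C20 alkene or of the silyl ether oxygen on the gold-bound alkyne before ring A has formed; stalling after the first ring closure; or acid-induced migration of the new C8=C17 double bond into conjugation with the ketone. Fallback (known reactions, one bond at a time, ring B through a silyl enol ether): the fallback sets out from 17. Only the dioxolane is hydrolysed (1 M HCl, THF) to give the C-silylated enynone (6S,9R)-9-{2-[(tert-butyldiphenylsilyl)oxy]ethyl}-6-chloro-4,4-dimethyl-8-methylidene-11-(trimethylsilyl)undec-10-yn-2-one F1. With the alkyne masked by silicon, the known gold-catalysed hydroalkylation of an unactivated alkene by a simple ketone (same gold catalyst, toluene, 80 °C) closes ring A to 1-[(1S,2R,4S)-2-{(3R)-5-[(tert-butyldiphenylsilyl)oxy]-1-(trimethylsilyl)pent-1-yn-3-yl}-4-chloro-2,6,6-trimethylcyclohexyl]ethan-1-one F2. K2CO3 in MeOH frees the alkyne and gives 19, which is now isolated. t-BuMe2SiOTf and Et3N (CH2Cl2, −78 °C) give the less substituted silyl enol ether tert-butyl({1-[(1S,2R,4S)-2-{(3S)-5-[(tert-butyldiphenylsilyl)oxy]pent-1-yn-3-yl}-4-chloro-2,6,6-trimethylcyclohexyl]ethenyl}oxy)dimethylsilane F3. The known gold-catalysed 6-exo-dig addition of a silyl enol ether to a terminal alkyne ((acetonitrile)[(2-biphenyl)di-tert-butylphosphine]gold hexafluoroantimonate, CH2Cl2/MeOH, rt) then closes ring B and returns to the route at 20.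

2. Step 10 (alkynylalane opening of the epoxy alcohol). What may go wrong: attack at the fully substituted epoxide carbon C10, Lewis acid-induced rearrangement of the trisubstituted epoxide, or opening of the dioxolane by the alane. Fallback: the fallback sets out from 12. The primary allylic alcohol is phosphorylated (ClP(O)(OEt)2, DMAP, CH2Cl2) to give (2E)-5-[(tert-butyldiphenylsilyl)oxy]-2-[(2S)-2-chloro-4,4-dimethyl-5-(2-methyl-1,3-dioxolan-2-yl)pentyl]pent-2-en-1-yl diethyl phosphate F4. A copper-catalysed enantioselective SN2′ substitution with iBu2Al–C≡C–SiMe3 (CuCl2·2H2O and a chiral sulfonate-bearing N-heterocyclic carbene silver complex, THF, −30 °C) delivers the alkynyl group to C9 with transposition of the double bond. This sets C9 by catalyst control, makes the C10=C20 alkene directly and returns to the route at 17, so that steps 9, 11 and 12 are bypassed as well.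

3. Step 20 (imide closure). What may go wrong: retro-aldol cleavage or epimerisation at C13 in basic ammonia before the ring closes, or attack of ammonia at the ring carbonyl of the oxazolidinone. Fallback: the fallback sets out from 27. LiOH/H2O2 (THF/H2O, 0 °C) removes the auxiliary and gives (2R,3S)-4-[(1S,4R,4aS,7S,8aR)-7-chloro-4-hydroxy-5,5,8a-trimethyl-2-methylidenedecahydronaphthalen-1-yl]-3-hydroxy-2-(2-methoxy-2-oxoethyl)butanoic acid F5. Activation as the mixed anhydride (isobutyl chloroformate, N-methylmorpholine, THF, −20 °C) and NH3 give methyl (3R,4S)-3-carbamoyl-5-[(1S,4R,4aS,7S,8aR)-7-chloro-4-hydroxy-5,5,8a-trimethyl-2-methylidenedecahydronaphthalen-1-yl]-4-hydroxypentanoate F6. K2CO3 in MeOH at 0 °C then closes the amide nitrogen onto the methyl ester and returns to the route at 28.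

**Further compounds**

F1 | step 14 | (6S,9R)-9-{2-[(tert-butyldiphenylsilyl)oxy]ethyl}-6-chloro-4,4-dimethyl-8-methylidene-11-(trimethylsilyl)undec-10-yn-2-one | CC(=O)CC(C)(C)C[C@H](Cl)CC(=C)[C@H](C#C[Si](C)(C)C)CCO[Si](c1ccccc1)(c1ccccc1)C(C)(C)C
F2 | step 14 | 1-[(1S,2R,4S)-2-{(3R)-5-[(tert-butyldiphenylsilyl)oxy]-1-(trimethylsilyl)pent-1-yn-3-yl}-4-chloro-2,6,6-trimethylcyclohexyl]ethan-1-one | CC(=O)[C@H]1C(C)(C)C[C@H](Cl)C[C@]1(C)[C@H](C#C[Si](C)(C)C)CCO[Si](c1ccccc1)(c1ccccc1)C(C)(C)C
F3 | step 14 | tert-butyl({1-[(1S,2R,4S)-2-{(3S)-5-[(tert-butyldiphenylsilyl)oxy]pent-1-yn-3-yl}-4-chloro-2,6,6-trimethylcyclohexyl]ethenyl}oxy)dimethylsilane | C=C(O[Si](C)(C)C(C)(C)C)[C@H]1C(C)(C)C[C@H](Cl)C[C@]1(C)[C@H](C#C)CCO[Si](c1ccccc1)(c1ccccc1)C(C)(C)C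
F4 | step 10 | (2E)-5-[(tert-butyldiphenylsilyl)oxy]-2-[(2S)-2-chloro-4,4-dimethyl-5-(2-methyl-1,3-dioxolan-2-yl)pentyl]pent-2-en-1-yl diethyl phosphate | CCOP(=O)(OCC)OC/C(C[C@@H](Cl)CC(C)(C)CC1(C)OCCO1)=C/CCO[Si](c1ccccc1)(c1ccccc1)C(C)(C)C
F5 | step 20 | (2R,3S)-4-[(1S,4R,4aS,7S,8aR)-7-chloro-4-hydroxy-5,5,8a-trimethyl-2-methylidenedecahydronaphthalen-1-yl]-3-hydroxy-2-(2-methoxy-2-oxoethyl)butanoic acid | C=C1C[C@@H](O)[C@H]2C(C)(C)C[C@H](Cl)C[C@]2(C)[C@H]1C[C@H](O)[C@@H](CC(=O)OC)C(=O)O
F6 | step 20 | methyl (3R,4S)-3-carbamoyl-5-[(1S,4R,4aS,7S,8aR)-7-chloro-4-hydroxy-5,5,8a-trimethyl-2-methylidenedecahydronaphthalen-1-yl]-4-hydroxypentanoate | C=C1C[C@@H](O)[C@H]2C(C)(C)C[C@H](Cl)C[C@]2(C)[C@H]1C[C@H](O)[C@@H](CC(=O)OC)C(N)=O
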